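The readings were generated by integration with made-up constants, noise included.

The amounts charged and the earlier readings were these.

| setting | summer | autumn | winter | oak | birch | larch | elm |
|---|---|---|---|---|---|---|---|
| starting material | 0.27 M | 1.4 M | 0.61 M | 0.20 M | 0.61 M | 0.20 M | 1.0 M |
| reagent | 1.22 M | 1.22 M | 1.22 M | 2.50 M | 1.22 M | 1.22 M | 0.800 M |
| protic impurity | 0.122 M | 0.122 M | 0.052 M | 0.122 M | 0.122 M | 0.0400 M | 0.0600 M |
| remark | run made earlier | run made earlier | run made earlier |  |  |  |  |
| time |  |  |  | 2.5 h | 2.5 h | 2.5 h | 2.5 h |

| run | time / min | product / % |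
|---|---|---|
| summer | 15.0 | 2 |
| summer | 30.0 | 0 |
| summer | 50.0 | 1 |
| summer | 60.0 | 4 |
| summer | 80.0 | 4 |
| summer | 90.0 | 6 |
| summer | 120 | 9 |
| autumn | 15.0 | 0 |
| autumn | 30.0 | 5 |
| autumn | 50.0 | 22 |
| autumn | 60.0 | 36 |
| autumn | 80.0 | 53 |
| autumn | 90.0 | 61 |
| autumn | 120 | 76 |
| winter | 10.0 | 0 |
| winter | 25.0 | 0 |
| winter | 50.0 | 5 |
| winter | 80.0 | 16 |
| winter | 120 | 46 |

(each reading ± 1.5 percentage points)

* all flasks from highest to lowest amount of product, in percent of the starting material charged, at 2.5 h (oak / birch / larch / elm)
* the amount of product, in percent of the starting material charged of the flask you put first, at 2.5 h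
* the amount of product, in percent of the starting material charged of the flask you put last, at 2.5 h

- what was read earlier has a scatter of 1.5 percentage points, one standard deviation

Amounts led me to the order of the rate: autumn read 5% of the charge as product at 30.0 min but 36% at 60.0 min, and a climb that steepens as product gathers suggested that product's own concentration sets the order, as in autocatalysis. I therefore took y, the fraction of the charge present as product, and read its logarithmic slope in two separate runs. In autumn, around y = 29.0%, the slope between 50.0 min and 60.0 min was 0.0492 min⁻¹; in winter, around y = 31.0%, the slope between 80.0 min and 120 min was 0.0264 min⁻¹. Divided by the starting material left, taken as charge times one minus y, the two readings parted: 0.0495 L mol⁻¹ min⁻¹ for autumn, 0.0627 L mol⁻¹ min⁻¹ for winter. Autumn was the one that cheated, for if each product takes one reagent, as I assumed, autumn retained 66.7% of its reagent and winter 84.5%. Dividing by the reagent left as well gave 0.0609 L^2 mol⁻² min⁻¹ and 0.0608 L^2 mol⁻² min⁻¹. Their mean, 0.0609 L^2 mol⁻² min⁻¹, is my growth constant, the logarithmic slope of product per unit of starting material and reagent left, and it remains a reading with the scatter of those points.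

At the start elm multiplied at 0.0487 min⁻¹ and birch at 0.0453 min⁻¹, a slight lead for elm. With product at 0.5 of the charge, however, and each product having taken one reagent as I assumed, birch kept 75.0% of its reagent and elm 37.5%, so in my reckoning, which counted the reagent lost and set aside the loss of starting material, the starting slope times the reagent kept came to 0.0340 min⁻¹ for birch, more than the 0.0183 min⁻¹ for elm. My own order was therefore birch, elm, oak, larch, the last two having smaller products of charges.

The forecast gave elm > birch > oak > larch, with 56% first and 15% last, and noted “The reagent order is untested”; its first two places are the reverse of mine.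

The flasks gave birch > elm > oak > larch: birch 51.8%, elm 49.3%, oak 34.5%, larch 13.8%.

    starting material + reagent + product → 2 product (k = 9.70 × 10⁻⁴ L² mol⁻² s⁻¹)
    starting material + reagent → product (k = 5.30 × 10⁻⁶ L mol⁻¹ s⁻¹)
    starting material + protic impurity → quenched substrate (k = 9.00 × 10⁻⁴ L mol⁻¹ s⁻¹)

In birch the growth constant, applied to what was left, gives a slope of 0.0299 min⁻¹ at 1.25 h and 0.00969 min⁻¹ at 2.50 h, hence a multiplication by 4.42; product went from 12.1% to 51.8%. Larch stood lowest mainly because of the time it was given, for it held 13.8% at 2.50 h and 81.3% at 25.0 h. For birch read at 1.0 h, with 76.2% of its starting material and 96.3% of its reagent left, the slope is 0.0332 min⁻¹, and reckoning back from 12.1% gives 7.56%; that flask holds 7.39%.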